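The disconnection cuts the unbranched C26 chain of the hexacosyl ester at its midpoint, C13–C14 counted from the O-bearing carbon. Both halves are then primary C13 radicals, each available by decarboxylation of a C14 acid. A mixed Kolbe electrolysis of tetradecanoic (myristic) acid with 14-{[3-(4-acetoxyphenyl)propanoyl]oxy}tetradecanoic acid should forge this CH2–CH2 bond in one anodic operation, with the ester already in place. The step exploits the saturated, unfunctionalised polymethylene chain, which offers no competing site. The only anodically sensitive unit, the para-hydroxylated benzene ring, is masked as its acetate and freed at the end.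

Key step: step 3

Remark: the target has no stereocentre and no stereogenic double bond, so it is achiral and no step needs stereocontrol.

Step 1
Reactants: 1 3-(4-hydroxyphenyl)propanoic acid (phloretic acid)
Product: 2 3-(4-acetoxyphenyl)propanoic acid
Conditions: Ac2O (1.2 equiv), 2 M aq NaOH (2.2 equiv), 0 °C; then 2 M HCl to pH 2
Reagents that add atoms: acetic anhydride, CC(=O)OC(C)=O
Why: Schotten–Baumann O-acetylation of the phenoxide; any mixed anhydride formed at the carboxylate hydrolyses in the aqueous medium, and the acetoxy group later raises the oxidation potential of the ring for the anodic step.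

Step 2
Reactants: 2 3-(4-acetoxyphenyl)propanoic acid; 3 14-hydroxytetradecanoic acid
Product: 5 14-{[3-(4-acetoxyphenyl)propanoyl]oxy}tetradecanoic acid, via 3-(4-acetoxyphenyl)propanoyl chloride 4 (not isolated)
Conditions: (COCl)2, cat. DMF, CH2Cl2, 0 °C to rt, evaporate; then 3, pyridine, THF, 0 °C to rt; then H2O, rt; dilute HCl work-up
Reagents that add atoms: none
Why: Acid chloride formation followed by O-acylation of the primary alcohol through the acylpyridinium ion; the free carboxyl group of 3 is tolerated because any mixed anhydride is hydrolysed in the aqueous pyridine quench, as is usual for O-acyl-ω-hydroxy fatty acids.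

Step 3
Reactants: 5 14-{[3-(4-acetoxyphenyl)propanoyl]oxy}tetradecanoic acid; 6 tetradecanoic acid (myristic acid, 5 equiv)
Product: 7 hexacosyl 3-(4-acetoxyphenyl)propanoate
Conditions: undivided cell, smooth Pt anode and Pt cathode, KOH (5 mol% of total acid, added to 6 before 5), MeOH–hexane, 40–45 °C, constant current ca. 0.2 A cm⁻², stopped when 5 is consumed (bulk still acidic)
Reagents that add atoms: none
Why: One-electron oxidation of both carboxylates at the platinum anode gives acyloxy radicals that lose CO2, and the resulting tridecyl and 13-(acyloxy)tridecyl radicals combine in the anode layer to form the central C13–C14 CH2–CH2 bond. The closest known reaction type is the mixed (cross) Kolbe electrolysis of a fatty acid with an ω-functionalised acid or half ester. No ring is closed and no stereocentre is created. The step needs cross- over homo-coupling, which the fivefold excess of cheap 6 should secure statistically for the radical derived from 5; the expected co-products hexacosane and the symmetrical diester differ strongly in polarity from 7 and should be separable on silica. It also needs the radical pathway to win over the carbocation (non-Kolbe) pathway and the arene to stay intact, which unbranched primary radicals without α-heteroatom, a low degree of neutralisation, high current density and smooth platinum favour, while the acetoxy group deactivates the ring and thirteen methylene groups plus the ester insulate it from the carboxylate. Stopping while excess 6 keeps the bulk acidic prevents cathodically formed methoxide from attacking the aryl acetate or the alkyl ester.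

Step 4
Reactants: 7 hexacosyl 3-(4-acetoxyphenyl)propanoate
Product: 8 hexacosyl 3-(4-hydroxyphenyl)propanoate
Conditions: N2H4·H2O (1.5 equiv), THF, rt
Reagents that add atoms: none
Why: Chemoselective hydrazinolysis (aminolysis) of the aryl acetate; phenoxide is a far better leaving group than the hexacosyl alkoxide, so the alkyl ester should survive at room temperature.

Compound list
1 | 3-(4-hydroxyphenyl)propanoic acid (phloretic acid) | O=C(O)CCc1ccc(O)cc1 | starting material
2 | 3-(4-acetoxyphenyl)propanoic acid | CC(=O)Oc1ccc(CCC(=O)O)cc1 | intermediate
3 | 14-hydroxytetradecanoic acid | O=C(O)CCCCCCCCCCCCCO | starting material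
4 | 3-(4-acetoxyphenyl)propanoyl chloride | CC(=O)Oc1ccc(CCC(=O)Cl)cc1 | intermediate
5 | 14-{[3-(4-acetoxyphenyl)propanoyl]oxy}tetradecanoic acid | CC(=O)Oc1ccc(CCC(=O)OCCCCCCCCCCCCCC(=O)O)cc1 | intermediate
6 | tetradecanoic acid (myristic acid) | CCCCCCCCCCCCCC(=O)O | starting material
7 | hexacosyl 3-(4-acetoxyphenyl)propanoate | CCCCCCCCCCCCCCCCCCCCCCCCCCOC(=O)CCc1ccc(OC(C)=O)cc1 | intermediate
8 | hexacosyl 3-(4-hydroxyphenyl)propanoate | CCCCCCCCCCCCCCCCCCCCCCCCCCOC(=O)CCc1ccc(O)cc1 | target

Total step count: 4
Longest linear sequence: 4 steps (1 → 2 → 5 → 7 → 8); compounds 3 and 6 enter as purchased materials.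

Steps most likely to fail

Step 3. Homo-coupling may consume the radical derived from 5, waxy products may passivate the anode, and over-oxidation of the radical to a cation or anodic attack on the ring may compete. The fallback generates both radicals reductively and so avoids the anode. It sets out from 5 and 6. Acid 5 is converted with N-hydroxyphthalimide, DIC and cat. DMAP in CH2Cl2 into 1,3-dioxoisoindolin-2-yl 14-{[3-(4-acetoxyphenyl)propanoyl]oxy}tetradecanoate F1. Acid 6 is converted in the same way into 1,3-dioxoisoindolin-2-yl tetradecanoate F2. A nickel-electrocatalytic doubly decarboxylative coupling of F1 with an excess of F2 (NiCl2·6H2O, terpyridine-type ligand, AgNO3, Mg anode, RVC cathode, DMF) should then give the same CH2–CH2 bond. The fallback comes back to the route at 7.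

Step 2. The free carboxyl group of 3 may be acylated to a mixed anhydride, which can scramble acyl groups and lead to oligo-esters of 3. The fallback masks this carboxyl group and sets out from 3. Alkylation with benzyl bromide and KHCO3 in DMF gives benzyl 14-hydroxytetradecanoate F3. Steglich esterification of F3 with 2 (EDC·HCl, DMAP, CH2Cl2) gives benzyl 14-{[3-(4-acetoxyphenyl)propanoyl]oxy}tetradecanoate F4. Hydrogenolysis (H2, Pd/C, EtOAc) removes the benzyl group without touching the aryl acetate, and the fallback comes back at 5.

Step 4. The aminolysis may fail to discriminate between the two esters, so that the hexacosyl ester is also cleaved, or it may stall because the waxy substrate dissolves poorly. The fallback gives up chemoselective deprotection and sets out from 7. Complete saponification (LiOH, THF/MeOH/H2O, 50 °C) gives hexacosan-1-ol F5, which still carries the C13–C14 bond made in the key step. Fischer esterification of F5 with 1 (cat. p-TsOH, toluene, Dean–Stark, reflux) leaves the phenol unacylated, and the fallback comes back at 8.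

Further compounds
F1 | step 3 | 1,3-dioxoisoindolin-2-yl 14-{[3-(4-acetoxyphenyl)propanoyl]oxy}tetradecanoate | CC(=O)Oc1ccc(CCC(=O)OCCCCCCCCCCCCCC(=O)ON2C(=O)c3ccccc3C2=O)cc1
F2 | step 3 | 1,3-dioxoisoindolin-2-yl tetradecanoate | CCCCCCCCCCCCCC(=O)ON1C(=O)c2ccccc2C1=O
F3 | step 2 | benzyl 14-hydroxytetradecanoate | OCCCCCCCCCCCCCC(=O)OCc1ccccc1
F4 | step 2 | benzyl 14-{[3-(4-acetoxyphenyl)propanoyl]oxy}tetradecanoate | CC(=O)Oc1ccc(CCC(=O)OCCCCCCCCCCCCCC(=O)OCc2ccccc2)cc1
F5 | step 4 | hexacosan-1-ol | CCCCCCCCCCCCCCCCCCCCCCCCCCO
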